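## Retrosynthetic overview

1. The target is (−)-epicatechin-(4β→8)-(−)-epiafzelechin (flavan numbering; "upper" = catechol unit, "lower" = 4-hydroxyphenyl unit). It is released last by hydrogenolysis of its nona-O-benzyl ether 21.
2. Key disconnection: upper C4–lower C8 together with upper C4–C4a. Upper C4 is a diarylmethine carbon held between two phloroglucinol rings (C4a of the upper ring A, C8 of the lower ring A), and O1, O5 and O7 lie ortho/para to C4a. C4 can therefore enter as the aldehyde carbon of the open-chain aryl ether 18 and be arylated twice in one pot.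
3. The lower unit 11 comes from the analogous aldehyde 8 by the same ring closure, ended by hydride instead of an arene.
4. Both aldehydes come from an Evans syn-aldol of a (4S)-oxazolidinone glycolate (2 for the lower unit, 13 for the upper unit; sets C2/C3 of each unit), Weinreb amide formation, Pd C–O arylation with retention, and DIBAL-H reduction.
5. Ring order: lower pyran ring (step 5), then upper pyran ring and interflavan bond in one operation (step 10); all benzene rings are bought.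

Key step: step 10

Assumption: 2, 6 and 13 are taken as purchasable (each is otherwise one routine step from catalogue compounds), and the C4 cations 10 and 20 are drawn as benzylic carbocations although the charge is delocalised over O1, O5 and O7.

## Route

Step 1
Reactants: 1 4-(benzyloxy)benzaldehyde; 2 (4S)-4-benzyl-3-[(benzyloxy)acetyl]-1,3-oxazolidin-2-one
Product: 4 (4S)-4-benzyl-3-[(2S,3R)-2-(benzyloxy)-3-[4-(benzyloxy)phenyl]-3-hydroxypropanoyl]-1,3-oxazolidin-2-one, via boron enolate 3 (not isolated)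
Conditions: 2, Bu2BOTf, Et3N, CH2Cl2, −78 → 0 °C; then 1, −78 → 0 °C; pH 7 buffer, MeOH, H2O2, 0 °C
Reagents that add atoms: none
Why: Evans syn-aldol, in which the (Z)-boron enolate 3 reacts through a Zimmerman–Traxler chair on the face away from the auxiliary benzyl group and so sets the carbinol carbon (later C2) and the benzyloxy carbon (later C3) as the syn pair needed for a 2,3-cis flavan.

Step 2
Reactants: 4 (4S)-4-benzyl-3-[(2S,3R)-2-(benzyloxy)-3-[4-(benzyloxy)phenyl]-3-hydroxypropanoyl]-1,3-oxazolidin-2-one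
Product: 5 (2S,3R)-2-(benzyloxy)-3-[4-(benzyloxy)phenyl]-3-hydroxy-N-methoxy-N-methylpropanamide
Conditions: MeONHMe·HCl, AlMe3, CH2Cl2, −20 → 0 °C; aq. Rochelle salt
Reagents that add atoms: N,O-dimethylhydroxylamine hydrochloride, CNOC.Cl
Why: Weinreb transamidation of the N-acyl oxazolidinone by the aluminium amide, assisted by the free β-hydroxyl, should remove the auxiliary without touching either stereocentre.

Step 3
Reactants: 5 (2S,3R)-2-(benzyloxy)-3-[4-(benzyloxy)phenyl]-3-hydroxy-N-methoxy-N-methylpropanamide; 6 1,3-bis(benzyloxy)-5-bromobenzene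
Product: 7 (2S,3R)-2-(benzyloxy)-3-[4-(benzyloxy)phenyl]-3-[3,5-bis(benzyloxy)phenoxy]-N-methoxy-N-methylpropanamide
Conditions: 6 (1.3 equiv), [(allyl)PdCl]2 (2.5 mol%), RockPhos (6 mol%), Cs2CO3 (1.5 equiv), toluene, 90 °C
Reagents that add atoms: none
Why: Buchwald-type Pd-catalysed C–O cross-coupling of a secondary alcohol with an aryl bromide forms the aryl–oxygen bond, so the benzylic C–O bond is never broken and the carbinol configuration is retained, while the weak carbonate base should limit retro-aldol cleavage.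

Step 4
Reactants: 7 (2S,3R)-2-(benzyloxy)-3-[4-(benzyloxy)phenyl]-3-[3,5-bis(benzyloxy)phenoxy]-N-methoxy-N-methylpropanamide
Product: 8 (2S,3R)-2-(benzyloxy)-3-[4-(benzyloxy)phenyl]-3-[3,5-bis(benzyloxy)phenoxy]propanal
Conditions: DIBAL-H (1.5 equiv), THF, −78 °C; aq. Rochelle salt; aldehyde used crude at once
Reagents that add atoms: none
Why: Weinreb amide reduction, in which the chelated tetrahedral aluminium adduct persists at −78 °C and collapses to the aldehyde only on work-up, should avoid over-reduction and epimerisation of the α-benzyloxy centre.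

Step 5
Reactants: 8 (2S,3R)-2-(benzyloxy)-3-[4-(benzyloxy)phenyl]-3-[3,5-bis(benzyloxy)phenoxy]propanal
Product: 11 (2R,3R)-3,5,7-tris(benzyloxy)-2-[4-(benzyloxy)phenyl]chromane (3,5,7,4'-tetra-O-benzyl-(−)-epiafzelechin), via flavan-4-ol 9 (not isolated), via C4 cation 10 (not isolated)
Conditions: Et3SiH (5 equiv), Sc(OTf)3 (10 mol%), CH2Cl2, −40 → 0 °C
Reagents that add atoms: none
Why: Reductive Friedel–Crafts cycloalkylation, in which either of the two equivalent carbons ortho to the ether oxygen attacks the Sc-activated aldehyde (6-exo-trig), flavan-4-ol 9 ionises to the O1/O5/O7-stabilised cation 10 and triethylsilane delivers hydride (ionic hydrogenation), leaves C2 and C3 untouched.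

Step 6
Reactants: 12 3,4-bis(benzyloxy)benzaldehyde; 13 (4S)-3-[(benzyloxy)acetyl]-4-(propan-2-yl)-1,3-oxazolidin-2-one
Product: 15 (4S)-3-[(2S,3R)-2-(benzyloxy)-3-[3,4-bis(benzyloxy)phenyl]-3-hydroxypropanoyl]-4-(propan-2-yl)-1,3-oxazolidin-2-one, via boron enolate 14 (not isolated)
Conditions: 13, Bu2BOTf, Et3N, CH2Cl2, −78 → 0 °C; then 12, −78 → 0 °C; pH 7 buffer, MeOH, H2O2, 0 °C
Reagents that add atoms: none
Why: Evans syn-aldol as in step 1, run here with the valine-derived glycolate imide 13, whose (4S)-isopropyl group shields the same face of the (Z)-boron enolate 14 in the Zimmerman–Traxler chair and so sets C2 and C3 of the upper unit as the same syn pair.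

Step 7
Reactants: 15 (4S)-3-[(2S,3R)-2-(benzyloxy)-3-[3,4-bis(benzyloxy)phenyl]-3-hydroxypropanoyl]-4-(propan-2-yl)-1,3-oxazolidin-2-one
Product: 16 (2S,3R)-2-(benzyloxy)-3-[3,4-bis(benzyloxy)phenyl]-3-hydroxy-N-methoxy-N-methylpropanamide
Conditions: MeONHMe·HCl, AlMe3, CH2Cl2, −20 → 0 °C; aq. Rochelle salt
Reagents that add atoms: N,O-dimethylhydroxylamine hydrochloride, CNOC.Cl
Why: Weinreb transamidation as in step 2 should remove the auxiliary with both stereocentres intact.

Step 8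
Reactants: 16 (2S,3R)-2-(benzyloxy)-3-[3,4-bis(benzyloxy)phenyl]-3-hydroxy-N-methoxy-N-methylpropanamide; 6 1,3-bis(benzyloxy)-5-bromobenzene
Product: 17 (2S,3R)-2-(benzyloxy)-3-[3,4-bis(benzyloxy)phenyl]-3-[3,5-bis(benzyloxy)phenoxy]-N-methoxy-N-methylpropanamide
Conditions: 6 (1.3 equiv), [(allyl)PdCl]2 (2.5 mol%), RockPhos (6 mol%), Cs2CO3 (1.5 equiv), toluene, 90 °C
Reagents that add atoms: none
Why: Pd-catalysed C–O cross-coupling as in step 3 attaches ring A of the upper unit through O1 with retention at the carbinol carbon, because only the aryl–oxygen bond is formed.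

Step 9
Reactants: 17 (2S,3R)-2-(benzyloxy)-3-[3,4-bis(benzyloxy)phenyl]-3-[3,5-bis(benzyloxy)phenoxy]-N-methoxy-N-methylpropanamide
Product: 18 (2S,3R)-2-(benzyloxy)-3-[3,4-bis(benzyloxy)phenyl]-3-[3,5-bis(benzyloxy)phenoxy]propanal
Conditions: DIBAL-H (1.5 equiv), THF, −78 °C; aq. Rochelle salt; aldehyde used crude at once
Reagents that add atoms: none
Why: Weinreb amide reduction as in step 4 should stop at the aldehyde without epimerisation.

Step 10
Reactants: 18 (2S,3R)-2-(benzyloxy)-3-[3,4-bis(benzyloxy)phenyl]-3-[3,5-bis(benzyloxy)phenoxy]propanal; 11 (2R,3R)-3,5,7-tris(benzyloxy)-2-[4-(benzyloxy)phenyl]chromane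
Product: 21 3,5,7,3',4'-penta-O-benzyl-epicatechin-(4β→8)-3,5,7,4'-tetra-O-benzyl-epiafzelechin, via flavan-4-ol 19 (not isolated), via C4 cation 20 (not isolated)
Conditions: 11 (3 equiv, excess recovered), Sc(OTf)3 (10 mol%), 4 Å MS, CH2Cl2, −40 °C; 18 added over 1 h; → 0 °C
Reagents that add atoms: none
Why: Proposed new method: Sc(OTf)3 activates the chelated α-benzyloxy aldehyde of 18, either of the two equivalent carbons ortho to the ether oxygen of its 3,5-bis(benzyloxy)phenoxy ring attacks it (Friedel–Crafts hydroxyalkylation, 6-exo-trig, closing the upper pyran ring through C4–C4a) to give flavan-4-ol 19, the same catalyst ionises 19 to cation 20, which O1, O5 and O7 stabilise, and C8 of 11 traps 20 to form the C4–C8 bond. The closest known reaction types are the twofold Friedel–Crafts arylation of an aldehyde in which the first arylation is a ring closure (9-arylxanthenes from 2-aryloxybenzaldehydes and arenes) and the Lewis acid coupling of 4-oxygenated 2,3-cis-flavans with flavan-3-ol nucleophiles, which runs through the same kind of cation as 20. C2 and C3 are carried in unchanged from 18, and the new stereocentre C4 is set by attack on the half-chair cation from the face anti to the pseudoaxial 3-benzyloxy group and the 2-aryl group, which should give the 3,4-trans (4β) bond. The step needs C8 over C6 on 11, which should follow from C6 lying between two benzyloxy groups, and cross- over self-arylation, which the excess of 11 and the slow addition of 18 should secure. Should 11 add to the aldehyde before ring closure, the diarylmethyl cation so formed is closed by the same ortho carbon, so both orders lead to 21.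

Step 11
Reactants: 21 3,5,7,3',4'-penta-O-benzyl-epicatechin-(4β→8)-3,5,7,4'-tetra-O-benzyl-epiafzelechin
Product: 22 (−)-epicatechin-(4β→8)-(−)-epiafzelechin
Conditions: H2 (1 atm), Pd(OH)2/C, THF–MeOH–H2O, rt
Reagents that add atoms: none
Why: Hydrogenolysis over Pearlman's catalyst should cleave all nine benzyl ethers under neutral conditions that leave the acid-labile interflavan bond and the five stereocentres intact.

## Compound list

1 | 4-(benzyloxy)benzaldehyde | O=Cc1ccc(OCc2ccccc2)cc1 | starting material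
2 | (4S)-4-benzyl-3-[(benzyloxy)acetyl]-1,3-oxazolidin-2-one | O=C(COCc1ccccc1)N1[C@@H](Cc2ccccc2)COC1=O | starting material
3 | dibutylboron (Z)-enolate of 2 | CCCCB(CCCC)O/C(=C\OCc1ccccc1)N1[C@@H](Cc2ccccc2)COC1=O | intermediate
4 | (4S)-4-benzyl-3-[(2S,3R)-2-(benzyloxy)-3-[4-(benzyloxy)phenyl]-3-hydroxypropanoyl]-1,3-oxazolidin-2-one | O=C([C@@H](OCc1ccccc1)[C@H](O)c1ccc(OCc2ccccc2)cc1)N1[C@@H](Cc2ccccc2)COC1=O | intermediate
5 | (2S,3R)-2-(benzyloxy)-3-[4-(benzyloxy)phenyl]-3-hydroxy-N-methoxy-N-methylpropanamide | CON(C)C(=O)[C@@H](OCc1ccccc1)[C@H](O)c1ccc(OCc2ccccc2)cc1 | intermediate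
6 | 1,3-bis(benzyloxy)-5-bromobenzene | Brc1cc(OCc2ccccc2)cc(OCc2ccccc2)c1 | starting material
7 | (2S,3R)-2-(benzyloxy)-3-[4-(benzyloxy)phenyl]-3-[3,5-bis(benzyloxy)phenoxy]-N-methoxy-N-methylpropanamide | CON(C)C(=O)[C@@H](OCc1ccccc1)[C@H](Oc1cc(OCc2ccccc2)cc(OCc2ccccc2)c1)c1ccc(OCc2ccccc2)cc1 | intermediate
8 | (2S,3R)-2-(benzyloxy)-3-[4-(benzyloxy)phenyl]-3-[3,5-bis(benzyloxy)phenoxy]propanal | O=C[C@@H](OCc1ccccc1)[C@H](Oc1cc(OCc2ccccc2)cc(OCc2ccccc2)c1)c1ccc(OCc2ccccc2)cc1 | intermediate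
9 | (2R,3R)-3,5,7-tris(benzyloxy)-2-[4-(benzyloxy)phenyl]chroman-4-ol (both C4 epimers) | OC1c2c(OCc3ccccc3)cc(OCc3ccccc3)cc2O[C@H](c2ccc(OCc3ccccc3)cc2)[C@@H]1OCc1ccccc1 | intermediate
10 | (2R,3R)-3,5,7-tris(benzyloxy)-2-[4-(benzyloxy)phenyl]chroman-4-ylium (C4 cation) | [CH+]1c2c(OCc3ccccc3)cc(OCc3ccccc3)cc2O[C@H](c2ccc(OCc3ccccc3)cc2)[C@@H]1OCc1ccccc1 | intermediate
11 | (2R,3R)-3,5,7-tris(benzyloxy)-2-[4-(benzyloxy)phenyl]chromane (3,5,7,4'-tetra-O-benzyl-(−)-epiafzelechin) | C1c2c(OCc3ccccc3)cc(OCc3ccccc3)cc2O[C@H](c2ccc(OCc3ccccc3)cc2)[C@@H]1OCc1ccccc1 | intermediate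
12 | 3,4-bis(benzyloxy)benzaldehyde | O=Cc1ccc(OCc2ccccc2)c(OCc2ccccc2)c1 | starting material
13 | (4S)-3-[(benzyloxy)acetyl]-4-(propan-2-yl)-1,3-oxazolidin-2-one | O=C(COCc1ccccc1)N1[C@@H](C(C)C)COC1=O | starting material
14 | dibutylboron (Z)-enolate of 13 | CCCCB(CCCC)O/C(=C\OCc1ccccc1)N1[C@@H](C(C)C)COC1=O | intermediate
15 | (4S)-3-[(2S,3R)-2-(benzyloxy)-3-[3,4-bis(benzyloxy)phenyl]-3-hydroxypropanoyl]-4-(propan-2-yl)-1,3-oxazolidin-2-one | O=C([C@@H](OCc1ccccc1)[C@H](O)c1ccc(OCc2ccccc2)c(OCc2ccccc2)c1)N1[C@@H](C(C)C)COC1=O | intermediate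
16 | (2S,3R)-2-(benzyloxy)-3-[3,4-bis(benzyloxy)phenyl]-3-hydroxy-N-methoxy-N-methylpropanamide | CON(C)C(=O)[C@@H](OCc1ccccc1)[C@H](O)c1ccc(OCc2ccccc2)c(OCc2ccccc2)c1 | intermediate
17 | (2S,3R)-2-(benzyloxy)-3-[3,4-bis(benzyloxy)phenyl]-3-[3,5-bis(benzyloxy)phenoxy]-N-methoxy-N-methylpropanamide | CON(C)C(=O)[C@@H](OCc1ccccc1)[C@H](Oc1cc(OCc2ccccc2)cc(OCc2ccccc2)c1)c1ccc(OCc2ccccc2)c(OCc2ccccc2)c1 | intermediate
18 | (2S,3R)-2-(benzyloxy)-3-[3,4-bis(benzyloxy)phenyl]-3-[3,5-bis(benzyloxy)phenoxy]propanal | O=C[C@@H](OCc1ccccc1)[C@H](Oc1cc(OCc2ccccc2)cc(OCc2ccccc2)c1)c1ccc(OCc2ccccc2)c(OCc2ccccc2)c1 | intermediate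
19 | (2R,3R)-3,5,7-tris(benzyloxy)-2-[3,4-bis(benzyloxy)phenyl]chroman-4-ol (both C4 epimers) | OC1c2c(OCc3ccccc3)cc(OCc3ccccc3)cc2O[C@H](c2ccc(OCc3ccccc3)c(OCc3ccccc3)c2)[C@@H]1OCc1ccccc1 | intermediate
20 | (2R,3R)-3,5,7-tris(benzyloxy)-2-[3,4-bis(benzyloxy)phenyl]chroman-4-ylium (C4 cation) | [CH+]1c2c(OCc3ccccc3)cc(OCc3ccccc3)cc2O[C@H](c2ccc(OCc3ccccc3)c(OCc3ccccc3)c2)[C@@H]1OCc1ccccc1 | intermediate
21 | 3,5,7,3',4'-penta-O-benzyl-epicatechin-(4β→8)-3,5,7,4'-tetra-O-benzyl-epiafzelechin (nona-O-benzyl ether of 22; upper unit 2R,3R,4R, lower unit 2R,3R) | c1ccccc1COc1ccc([C@H]2Oc3c(c(OCc5ccccc5)cc(OCc5ccccc5)c3[C@H]3c4c(OCc5ccccc5)cc(OCc5ccccc5)cc4O[C@H](c4ccc(OCc5ccccc5)c(OCc5ccccc5)c4)[C@@H]3OCc3ccccc3)C[C@H]2OCc2ccccc2)cc1 | intermediate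
22 | (−)-epicatechin-(4β→8)-(−)-epiafzelechin; (2R,3R)-8-[(2R,3R,4R)-2-(3,4-dihydroxyphenyl)-3,5,7-trihydroxychroman-4-yl]-2-(4-hydroxyphenyl)chromane-3,5,7-triol | Oc1ccc([C@H]2Oc3c(c(O)cc(O)c3[C@H]3c4c(O)cc(O)cc4O[C@H](c4ccc(O)c(O)c4)[C@@H]3O)C[C@H]2O)cc1 | target

## Summary and risks

Total step count: 11. Longest linear sequence: 7 steps (steps 1–5, 10, 11).

Steps most likely to fail:

1. Step 10 (carries the label). Intermolecular arylation and oligomerisation may outrun ring closure, the open-chain benzylic aryl ether may ionise at C2 and fragment before the aldehyde reacts, and enolisation may erode C3. The fallback sets out from 18 and uses known chemistry. Under the conditions of step 5 (Et3SiH, Sc(OTf)3), 18 should close to (2R,3R)-3,5,7-tris(benzyloxy)-2-[3,4-bis(benzyloxy)phenyl]chromane F1. This is penta-O-benzyl-(−)-epicatechin, which exhaustive benzylation of purchased (−)-epicatechin with NaH/BnBr would also give, independently of 18. DDQ in CH2Cl2 with 2-ethoxyethanol should then oxidise the C4 methylene to 4β-(2-ethoxyethoxy)-3,5,7,3',4'-penta-O-benzyl-(−)-epicatechin F2. TMSOTf-catalysed coupling of F2 with an excess of 11 at −78 °C, the established interflavan bond formation from a 4-alkoxyflavan, comes back to the route at 21.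

2. Step 3 (step 8 is the same reaction on 16). β-Hydride elimination of the palladium alkoxide, retro-aldol cleavage of the β-hydroxy amide, or sluggish coupling of the hindered benzylic alcohol may prevail. The fallback sets out from 4 and forms the same aryl–oxygen bond by SNAr on a substrate without a carbonyl group. LiBH4 in THF/MeOH removes the auxiliary reductively to give (1R,2R)-2-(benzyloxy)-1-[4-(benzyloxy)phenyl]propane-1,3-diol F3. TBDPSCl/imidazole protects the primary hydroxyl to give (1R,2R)-2-(benzyloxy)-1-[4-(benzyloxy)phenyl]-3-[(tert-butyldiphenylsilyl)oxy]propan-1-ol F4. NaH and excess 1,3,5-trifluorobenzene in DMF arylate the benzylic alkoxide to tert-butyl{[(2R,3R)-2-(benzyloxy)-3-[4-(benzyloxy)phenyl]-3-(3,5-difluorophenoxy)propyl]oxy}diphenylsilane F5. BnONa in NMP at 100–120 °C replaces both remaining fluorides to give tert-butyl{[(2R,3R)-2-(benzyloxy)-3-[4-(benzyloxy)phenyl]-3-[3,5-bis(benzyloxy)phenoxy]propyl]oxy}diphenylsilane F6. TBAF frees (2R,3R)-2-(benzyloxy)-3-[4-(benzyloxy)phenyl]-3-[3,5-bis(benzyloxy)phenoxy]propan-1-ol F7. Dess–Martin oxidation comes back to the route at 8, so steps 2 to 4 are bypassed.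

3. Step 5. Hydride may be transferred to the activated aldehyde before ring closure (reduction or reductive etherification), or cation 10 may be arylated by a second molecule faster than it is reduced. The fallback sets out from 8 and avoids any C4 cation. NaBH4 gives (2R,3R)-2-(benzyloxy)-3-[4-(benzyloxy)phenyl]-3-[3,5-bis(benzyloxy)phenoxy]propan-1-ol F7 (the alcohol of the preceding fallback). Tf2O with 2,6-di-tert-butyl-4-methylpyridine in CH2Cl2 at −78 °C gives (2R,3R)-2-(benzyloxy)-3-[4-(benzyloxy)phenyl]-3-[3,5-bis(benzyloxy)phenoxy]propyl trifluoromethanesulfonate F8. On warming, F8 should alkylate the ortho carbon of the phenoxy ring (intramolecular Friedel–Crafts alkylation by a primary triflate) and come back to the route at 11.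

Further compounds

F1 | step 10 | (2R,3R)-3,5,7-tris(benzyloxy)-2-[3,4-bis(benzyloxy)phenyl]chromane (penta-O-benzyl-(−)-epicatechin) | C1c2c(OCc3ccccc3)cc(OCc3ccccc3)cc2O[C@H](c2ccc(OCc3ccccc3)c(OCc3ccccc3)c2)[C@@H]1OCc1ccccc1
F2 | step 10 | 4β-(2-ethoxyethoxy)-3,5,7,3',4'-penta-O-benzyl-(−)-epicatechin | CCOCCO[C@H]1c2c(OCc3ccccc3)cc(OCc3ccccc3)cc2O[C@H](c2ccc(OCc3ccccc3)c(OCc3ccccc3)c2)[C@@H]1OCc1ccccc1
F3 | step 3 | (1R,2R)-2-(benzyloxy)-1-[4-(benzyloxy)phenyl]propane-1,3-diol | OC[C@@H](OCc1ccccc1)[C@H](O)c1ccc(OCc2ccccc2)cc1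
F4 | step 3 | (1R,2R)-2-(benzyloxy)-1-[4-(benzyloxy)phenyl]-3-[(tert-butyldiphenylsilyl)oxy]propan-1-ol | CC(C)(C)[Si](c1ccccc1)(c1ccccc1)OC[C@@H](OCc1ccccc1)[C@H](O)c1ccc(OCc2ccccc2)cc1
F5 | step 3 | tert-butyl{[(2R,3R)-2-(benzyloxy)-3-[4-(benzyloxy)phenyl]-3-(3,5-difluorophenoxy)propyl]oxy}diphenylsilane | CC(C)(C)[Si](c1ccccc1)(c1ccccc1)OC[C@@H](OCc1ccccc1)[C@H](Oc1cc(F)cc(F)c1)c1ccc(OCc2ccccc2)cc1
F6 | step 3 | tert-butyl{[(2R,3R)-2-(benzyloxy)-3-[4-(benzyloxy)phenyl]-3-[3,5-bis(benzyloxy)phenoxy]propyl]oxy}diphenylsilane | CC(C)(C)[Si](c1ccccc1)(c1ccccc1)OC[C@@H](OCc1ccccc1)[C@H](Oc1cc(OCc2ccccc2)cc(OCc2ccccc2)c1)c1ccc(OCc2ccccc2)cc1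
F7 | step 3 | (2R,3R)-2-(benzyloxy)-3-[4-(benzyloxy)phenyl]-3-[3,5-bis(benzyloxy)phenoxy]propan-1-ol | OC[C@@H](OCc1ccccc1)[C@H](Oc1cc(OCc2ccccc2)cc(OCc2ccccc2)c1)c1ccc(OCc2ccccc2)cc1
F8 | step 5 | (2R,3R)-2-(benzyloxy)-3-[4-(benzyloxy)phenyl]-3-[3,5-bis(benzyloxy)phenoxy]propyl trifluoromethanesulfonate | O=S(=O)(OC[C@@H](OCc1ccccc1)[C@H](Oc1cc(OCc2ccccc2)cc(OCc2ccccc2)c1)c1ccc(OCc2ccccc2)cc1)C(F)(F)F
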